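**Plan**

- Retrosynthesis: cut first the aryl–CHO bond of ring A (the formyl-bearing benzene). Then cut the two ring A C–C bonds C(O‑ether)–C(C=O) and C(CH3)–CH, which also opens the seven-membered lactone. Then cut the ester C–O at O7 and the vinyl C–O at O6 of ring B (the chromanone benzene), and last the pyranone ring.
- Enabling feature: in ring A the lactone carbonyl carbon and the diaryl-ether oxygen sit on adjacent carbons and are bound to the two vicinal oxygens O6 and O7 of ring B. An aryloxy-silyloxy-diene on O6 and a but-2-ynoate on O7 can therefore close ring A and the dioxepinone ring in one operation.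
- Forward order: ring B benzene (2,3-dimethoxytoluene) → pyranone ring → catechol → diene arm on O6 → ynoate arm on O7 → ring A plus lactone → desilylation → formylation.
- Stereochemistry: the target has no stereocentre. The E enol ether comes from thermodynamically controlled oxa-Michael addition, and the racemic sp3 carbon of the cycloadduct disappears on aromatisation.
- Design point: the enone arm is turned into the silyl dienol ether before O7 is unmasked. A free phenol never sits beside the β-aryloxy enone, where it would close to a 1,3-benzodioxole.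

Key step: step 9

Remark on the chemistry: chromanone numbering (O1, C2, C4=O, 5-CH3, O6, O7) is used for ring B throughout, and one equivalent of TBSOTf at −78 °C is assumed to leave the hindered chromanone carbonyl untouched.

**Step 1**
Reactants: 1 2,3-dimethoxytoluene
Product: 3 3,4-dimethoxy-5-methylphenol, via aryl pinacol boronate 2 (not isolated)
Conditions: [Ir(OMe)(cod)]2 (1 mol%), 4,4'-di-tert-butyl-2,2'-bipyridine (2 mol%), B2pin2 (0.55 equiv), THF, 80 °C; then KHSO5 (Oxone), acetone/H2O, 0 °C to rt
Reagents that add atoms: bis(pinacolato)diboron, CC1(C)OB(OC1(C)C)B1OC(C)(C)C(C)(C)O1 (boron and pinacolate in 2 only); potassium peroxymonosulfate, [K+].[O-]S(=O)(=O)OO (the phenol oxygen)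
Why: Sterically governed iridium-catalysed C–H borylation of a 1,2,3-trisubstituted benzene should take place only at C5, the one C–H without an ortho substituent, and oxidation of the C–B bond in the same flask (one-pot borylation/oxidation) delivers the phenol.

**Step 2**
Reactants: 3 3,4-dimethoxy-5-methylphenol; 4 3-methylbut-2-enoic acid
Product: 6 6,7-dimethoxy-2,2,5-trimethylchroman-4-one, via ortho-hydroxyaryl enone 5 (not isolated)
Conditions: P2O5 in MeSO3H (1:10 w/w), 70 °C
Reagents that add atoms: none
Why: Friedel–Crafts acylation should occur at the carbon ortho to OH, ortho to CH3 and para to the freely conjugating 3-methoxy group (the orcinol-to-orcacetophenone pattern, the site between OH and OCH3 being less reactive), and intramolecular oxa-Michael addition of the phenol to the resulting enone then closes the 2,2-dimethylchromanone.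

**Step 3**
Reactants: 6 6,7-dimethoxy-2,2,5-trimethylchroman-4-one
Product: 7 6,7-dihydroxy-2,2,5-trimethylchroman-4-one
Conditions: BBr3 (3 equiv), CH2Cl2, −78 °C to 0 °C; then H2O
Reagents that add atoms: none
Why: Lewis-acid ether cleavage by BBr3 removes both aryl methyl groups, while the chroman O–C(CH3)2 bond, whose oxygen is a weakly basic vinylogous ester oxygen and whose carbon lies beta to the carbonyl, is expected to survive at low temperature.

**Step 4**
Reactants: 7 6,7-dihydroxy-2,2,5-trimethylchroman-4-one
Product: 8 7-(allyloxy)-6-hydroxy-2,2,5-trimethylchroman-4-one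
Conditions: allyl bromide (1.05 equiv), K2CO3 (1.05 equiv), DMF (degassed), 0 °C to rt
Reagents that add atoms: allyl bromide, C=CCBr
Why: Williamson etherification with one equivalent of mild base should alkylate only the 7-OH, which is para to the ketone and therefore much more acidic, and is also less hindered than the 6-OH flanked by the 5-methyl group, as is usual for 3,4-dihydroxyaryl ketones.

**Step 5**
Reactants: 8 7-(allyloxy)-6-hydroxy-2,2,5-trimethylchroman-4-one; 9 but-3-yn-2-one
Product: 10 7-(allyloxy)-2,2,5-trimethyl-6-[(E)-3-oxobut-1-enyloxy]chroman-4-one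
Conditions: 9 (1.2 equiv), DABCO (10 mol%), CH2Cl2, 0 °C to rt
Reagents that add atoms: none
Why: Amine-catalysed oxa-Michael addition of the phenol to the terminal ynone gives the thermodynamically preferred (E)-β-aryloxy enone, and with O7 capped no neighbouring phenol can add a second time.

**Step 6**
Reactants: 10 7-(allyloxy)-2,2,5-trimethyl-6-[(E)-3-oxobut-1-enyloxy]chroman-4-one
Product: 11 7-(allyloxy)-6-[(E)-3-(tert-butyldimethylsilyloxy)buta-1,3-dienyloxy]-2,2,5-trimethylchroman-4-one
Conditions: TBSOTf (1.05 equiv), Et3N (2 equiv), Et2O, −78 °C to 0 °C; work-up on Et3N-deactivated silica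
Reagents that add atoms: tert-butyldimethylsilyl triflate, CC(C)(C)[Si](C)(C)OS(=O)(=O)C(F)(F)F
Why: Soft enolisation silylates the most Lewis-basic carbonyl, that of the vinylogous ester, and deprotonation of its methyl group gives the Danishefsky-type silyl dienol ether with the E enol ether unchanged, whereas the chromanone carbonyl, flanked by the peri methyl group and the gem-dimethyl carbon, should react more slowly.

**Step 7**
Reactants: 11 7-(allyloxy)-6-[(E)-3-(tert-butyldimethylsilyloxy)buta-1,3-dienyloxy]-2,2,5-trimethylchroman-4-one
Product: 12 6-[(E)-3-(tert-butyldimethylsilyloxy)buta-1,3-dienyloxy]-7-hydroxy-2,2,5-trimethylchroman-4-one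
Conditions: Pd(PPh3)4 (3 mol%), morpholine (3 equiv), THF, rt; pH 7 buffer work-up, used at once
Reagents that add atoms: none
Why: In this Tsuji–Trost deallylation zerovalent palladium ionises the allyl aryl ether, whose para-acyl phenoxide is a good leaving group, and morpholine traps the allyl fragment, under basic aprotic conditions that a TBS dienol ether tolerates and with a diene that, unlike the enone, is no acceptor for the freed phenoxide.

**Step 8**
Reactants: 12 6-[(E)-3-(tert-butyldimethylsilyloxy)buta-1,3-dienyloxy]-7-hydroxy-2,2,5-trimethylchroman-4-one; 13 but-2-ynoic acid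
Product: 15 6-[(E)-3-(tert-butyldimethylsilyloxy)buta-1,3-dienyloxy]-2,2,5-trimethyl-4-oxochroman-7-yl but-2-ynoate, via but-2-ynoic anhydride 14 (not isolated)
Conditions: 13 (2.2 equiv), DCC (1.1 equiv), CH2Cl2, 0 °C, filter; filtrate added to 12, Et3N (1.5 equiv), CH2Cl2, −20 °C
Reagents that add atoms: none
Why: Acylation of the acidic 7-phenol by the preformed symmetric anhydride under amine base (anhydride esterification) keeps free but-2-ynoic acid away from the acid-labile dienol ether and avoids DMAP, which could add to the ynoate.

**Step 9**
Reactants: 15 6-[(E)-3-(tert-butyldimethylsilyloxy)buta-1,3-dienyloxy]-2,2,5-trimethyl-4-oxochroman-7-yl but-2-ynoate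
Product: 17 desformyl mollicellin A tert-butyldimethylsilyl ether (the depsidone with ring A bearing CH3 and OTBS, joined to ring B through the O6 ether and the O7 ester), via cyclohexa-1,4-diene cycloadduct 16 (not isolated)
Conditions: toluene (5 mM, degassed), 2,6-di-tert-butyl-4-methylpyridine (0.2 equiv), 90 °C; then rt, DDQ (1.2 equiv)
Reagents that add atoms: none
Why: Proposed new method: a thermal intramolecular (4+2) cycloaddition joins the electron-rich (E)-1-aryloxy-3-silyloxydiene on O6 to the aryl but-2-ynoate on O7, the nucleophilic CH2 terminus bonding to the methyl-bearing β-carbon and the aryloxy-bearing terminus to the α-carbon, and DDQ then abstracts hydride from the doubly allylic O-bearing CH of cyclohexa-1,4-diene 16 to give an arenium ion, stabilised by the aryloxy and silyloxy groups, that loses a proton from the ring CH2. The closest known reactions are the intermolecular Diels–Alder reactions of 1-alkoxy-3-silyloxybutadienes with alkynoates and the DDQ dehydrogenation of cyclohexa-1,4-dienes, whereas a catechol tether that closes a seven-membered lactone and an aromatisation that keeps the oxygen at the diene terminus have no precedent. Ring A closes as the six-membered ring of the cycloaddition, and the seven-membered lactone closes with it as the tether ring (diene terminus, O6, the two ring B carbons, O7, the ester carbonyl, the alkyne α-carbon) with the ester in its s-cis lactone conformation. The only new stereocentre, the CH(OAr) carbon of 16, forms racemic and is destroyed on aromatisation. Regioselectivity is secured twice, by the matched polarity of diene and ynoate and by the tether, which permits only this orientation. Dehydrogenation must outrun 1,4-elimination of the ring B phenoxide, which is addressed by the non-polar solvent, by a hindered pyridine that removes acid but cannot deprotonate the vinylogous CH2, and by adding DDQ at room temperature as soon as 15 is consumed.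

**Step 10**
Reactants: 17 desformyl mollicellin A tert-butyldimethylsilyl ether
Product: 18 desformyl mollicellin A (ring A phenol)
Conditions: TBAF (1.1 equiv), AcOH (1.2 equiv), THF, 0 °C
Reagents that add atoms: none
Why: Fluoride-mediated desilylation cleaves the aryl Si–O bond, and the acetic acid buffer should keep the medium from opening the activated seven-membered aryl lactone.

**Step 11**
Reactants: 18 desformyl mollicellin A
Product: 20 mollicellin A, via chloro(methoxy)methyl arene 19 (not isolated)
Conditions: Cl2CHOMe (2 equiv), TiCl4 (4 equiv), CH2Cl2, −20 °C to 0 °C; then 1 M HCl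
Reagents that add atoms: dichloromethyl methyl ether, COC(Cl)Cl
Why: In this Rieche formylation the titanium phenoxide of ring A is the most activated arene, and binding of the electrophile between the phenoxide and the neighbouring ether oxygen is expected to direct attack to the carbon between them, the known tendency of 3-alkoxyphenols, before aqueous hydrolysis of 19 releases the aldehyde.

**Compound list**

1 | 2,3-dimethoxytoluene | COc1cccc(C)c1OC | starting material
2 | 2-(3,4-dimethoxy-5-methylphenyl)-4,4,5,5-tetramethyl-1,3,2-dioxaborolane | COc1cc(cc(C)c1OC)B1OC(C)(C)C(C)(C)O1 | intermediate (not isolated)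
3 | 3,4-dimethoxy-5-methylphenol | COc1cc(O)cc(C)c1OC | intermediate
4 | 3-methylbut-2-enoic acid | CC(C)=CC(=O)O | starting material
5 | 1-(2-hydroxy-4,5-dimethoxy-6-methylphenyl)-3-methylbut-2-en-1-one | COc1cc(O)c(C(=O)C=C(C)C)c(C)c1OC | intermediate (not isolated)
6 | 6,7-dimethoxy-2,2,5-trimethylchroman-4-one | COc1cc2OC(C)(C)CC(=O)c2c(C)c1OC | intermediate
7 | 6,7-dihydroxy-2,2,5-trimethylchroman-4-one | Cc1c(O)c(O)cc2OC(C)(C)CC(=O)c12 | intermediate
8 | 7-(allyloxy)-6-hydroxy-2,2,5-trimethylchroman-4-one | C=CCOc1cc2OC(C)(C)CC(=O)c2c(C)c1O | intermediate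
9 | but-3-yn-2-one | CC(=O)C#C | starting material
10 | 7-(allyloxy)-2,2,5-trimethyl-6-[(E)-3-oxobut-1-enyloxy]chroman-4-one | C=CCOc1cc2OC(C)(C)CC(=O)c2c(C)c1O/C=C/C(C)=O | intermediate
11 | 7-(allyloxy)-6-[(E)-3-(tert-butyldimethylsilyloxy)buta-1,3-dienyloxy]-2,2,5-trimethylchroman-4-one | C=CCOc1cc2OC(C)(C)CC(=O)c2c(C)c1O/C=C/C(=C)O[Si](C)(C)C(C)(C)C | intermediate
12 | 6-[(E)-3-(tert-butyldimethylsilyloxy)buta-1,3-dienyloxy]-7-hydroxy-2,2,5-trimethylchroman-4-one | Oc1cc2OC(C)(C)CC(=O)c2c(C)c1O/C=C/C(=C)O[Si](C)(C)C(C)(C)C | intermediate
13 | but-2-ynoic acid | CC#CC(=O)O | starting material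
14 | but-2-ynoic anhydride | CC#CC(=O)OC(=O)C#CC | intermediate (not isolated)
15 | 6-[(E)-3-(tert-butyldimethylsilyloxy)buta-1,3-dienyloxy]-2,2,5-trimethyl-4-oxochroman-7-yl but-2-ynoate | CC#CC(=O)Oc1cc2OC(C)(C)CC(=O)c2c(C)c1O/C=C/C(=C)O[Si](C)(C)C(C)(C)C | intermediate (key-step precursor)
16 | cyclohexa-1,4-diene cycloadduct (ring A with sp3 CH(OAr) and CH2, racemic) | CC1=C2C(=O)Oc3cc4OC(C)(C)CC(=O)c4c(C)c3OC2C=C(O[Si](C)(C)C(C)(C)C)C1 | intermediate (not isolated)
17 | desformyl mollicellin A tert-butyldimethylsilyl ether | Cc1cc(O[Si](C)(C)C(C)(C)C)cc2c1C(=O)Oc1cc3c(c(C)c1O2)C(=O)CC(C)(C)O3 | intermediate (key-step product)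
18 | desformyl mollicellin A | Cc1cc(O)cc2c1C(=O)Oc1cc3c(c(C)c1O2)C(=O)CC(C)(C)O3 | intermediate
19 | chloro(methoxy)methyl arene (racemic, ring A carbon between OH and ether O) | Cc1cc(O)c(C(Cl)OC)c2c1C(=O)Oc1cc3c(c(C)c1O2)C(=O)CC(C)(C)O3 | intermediate (not isolated)
20 | mollicellin A | Cc1cc(O)c(C=O)c2c1C(=O)Oc1cc3c(c(C)c1O2)C(=O)CC(C)(C)O3 | target

**Count**

Total steps: 11. Longest linear sequence: 11 steps (1 to 20); compounds 4, 9 and 13 are bought.

**Steps most likely to fail**

Step 9. The cycloadduct may lose the ring B phenoxide by 1,4-elimination before DDQ can act, which opens the tether and leaves a depside-type benzoate, or the tethered cycloaddition may not reach the seven-membered transition state. The fallback is the classical diaryl-ether-then-lactone route, which sets out from 8 and returns at 18. Ullmann ether synthesis (CuI, picolinic acid, K3PO4, DMSO, 90 °C) of the 6-OH of 8 with allyl 4-(benzyloxy)-2-bromo-6-methylbenzoate F1, a ring A bromide that would have to be made separately, should give diaryl ether F2. Pd(PPh3)4 and morpholine would remove the allyl ether and the allyl ester together to give hydroxy acid F3. Lactonisation under high dilution (2-chloro-1-methylpyridinium iodide, Et3N, CH2Cl2) would close the seven-membered ring to ring A benzyl ether F4, and hydrogenolysis (H2, Pd/C, EtOAc) would give 18.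

Step 11. The electrophile may attack the other ortho carbon of the phenol (between OH and CH3, para to the ether oxygen) or ring B. The fallback uses that same preference to block the position, sets out from 18 and returns at 20. NBS (1 equiv, MeCN, 0 °C) should brominate the methyl-flanked carbon to give bromophenol F5. Rieche formylation of F5 can then occur on ring A only between OH and the ether oxygen, giving bromo aldehyde F6. Palladium-catalysed hydrodebromination (Pd(PPh3)4, HCO2Na, DMF, 80 °C) would then give 20.

Step 7. The freed, fairly acidic phenol or its phenoxide may protonate or desilylate the dienol ether during deallylation and work-up. The fallback never releases the phenol, sets out from 11 and returns at 15. Hydrostannolytic deallylation (Pd(PPh3)4 cat., Bu3SnH 1.05 equiv, CH2Cl2, rt) would give tributylstannyl phenoxide F7 and propene, and anhydride 14, added to the same flask at −20 °C, would acylate F7 directly to 15.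

**Further compounds**

F1 | step 9 | allyl 4-(benzyloxy)-2-bromo-6-methylbenzoate | C=CCOC(=O)c1c(C)cc(OCc2ccccc2)cc1Br
F2 | step 9 | allyl 2-[7-(allyloxy)-2,2,5-trimethyl-4-oxochroman-6-yloxy]-4-(benzyloxy)-6-methylbenzoate | C=CCOC(=O)c1c(C)cc(OCc2ccccc2)cc1Oc1c(C)c2C(=O)CC(C)(C)Oc2cc1OCC=C
F3 | step 9 | 4-(benzyloxy)-2-(7-hydroxy-2,2,5-trimethyl-4-oxochroman-6-yloxy)-6-methylbenzoic acid | OC(=O)c1c(C)cc(OCc2ccccc2)cc1Oc1c(C)c2C(=O)CC(C)(C)Oc2cc1O
F4 | step 9 | desformyl mollicellin A benzyl ether | Cc1cc(OCc4ccccc4)cc2c1C(=O)Oc1cc3c(c(C)c1O2)C(=O)CC(C)(C)O3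
F5 | step 11 | desformyl mollicellin A brominated on ring A between OH and CH3 | Cc1c(Br)c(O)cc2c1C(=O)Oc1cc3c(c(C)c1O2)C(=O)CC(C)(C)O3
F6 | step 11 | mollicellin A brominated on ring A between OH and CH3 | Cc1c(Br)c(O)c(C=O)c2c1C(=O)Oc1cc3c(c(C)c1O2)C(=O)CC(C)(C)O3
F7 | step 7 | tributylstannyl ether of phenol 12 | CCCC[Sn](CCCC)(CCCC)Oc1cc2OC(C)(C)CC(=O)c2c(C)c1O/C=C/C(=C)O[Si](C)(C)C(C)(C)C
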